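**Retrosynthetic overview**
1. The oxirane is made last, by C18‑hydroxyl‑directed epoxidation of the C14=C15 alkene of the seco acid.
2. C9–C10 is cut into an oxane alkyne (C1–C9) and a C10–C19 (E)‑vinyl iodide, joined by one‑pot methylalumination and Pd cross‑coupling.
3. The oxane comes from a Baeyer–Villiger ring expansion of a trans‑2,3‑disubstituted cyclopentanone to the δ‑lactone (C6, C7 carried over), then acetate‑enolate addition and axial hydride reduction (C3).
4. The side chain is cut at C15–C16: methylalumination of a chiral‑pool alkynol (C12) and inversion opening of a trans‑epoxy silyl ether (C16–C18).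
5. Ring order: purchased cyclopentenone → six‑membered lactone by ring expansion → oxane; the building‑block oxirane is opened on the way; the target oxirane is closed last.

Atom labels C1 (CO2H) to C19 follow the usual herboxidiene numbering.
Assumption: (S)‑p‑tol‑BINAP delivers hydride to the enone face that gives the (3S) centre in step 1; if the sense is the opposite, the (R)‑ligand is used.
The route is a proposal; no step has been run, and the selectivities quoted are expectations from the reaction classes.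

**Step 1**
Reactants: 1 3-methylcyclopent-2-en-1-one
Product: 3 (2S,3S)-2-{[(4-methoxybenzyl)oxy]methyl}-3-methylcyclopentan-1-one, via bis(silyl enol ether) 2 (not isolated)
Conditions: CuCl (5 mol%), NaOt-Bu (5 mol%), (S)-p-tol-BINAP (5 mol%), Ph2SiH2 (0.52 equiv), toluene, 0 °C; then Bu4N[Ph3SiF2], 4-MeOC6H4CH2OCH2Cl (freshly made), CH2Cl2, 0 °C to rt
Reagents that add atoms: 4-methoxybenzyl chloromethyl ether, COc1ccc(COCCl)cc1
Why: Ligated CuH adds hydride to one enone face (asymmetric conjugate reduction, sets C6) and the regio‑defined silyl enol ether is then alkylated anti to the ring methyl group, giving the trans ketone (C7) in a one‑pot reduction–alkylation of the Buchwald type.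

**Step 2**
Reactants: 3 (2S,3S)-2-{[(4-methoxybenzyl)oxy]methyl}-3-methylcyclopentan-1-one
Product: 4 (5S,6S)-6-{[(4-methoxybenzyl)oxy]methyl}-5-methyloxan-2-one
Conditions: mCPBA, Na2HPO4, CH2Cl2, 0 °C to rt
Reagents that add atoms: 3-chloroperbenzoic acid, OOC(=O)c1cccc(Cl)c1
Why: Baeyer–Villiger oxidation: after peracid addition the more substituted α‑carbon shifts from carbon to oxygen with retention, expanding the cyclopentanone to the six‑membered lactone and carrying C6 and C7 over unchanged.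

**Step 3**
Reactants: 4 (5S,6S)-6-{[(4-methoxybenzyl)oxy]methyl}-5-methyloxan-2-one; 5 methyl acetate
Product: 7 methyl 2-[(2R,5S,6S)-2-hydroxy-6-{[(4-methoxybenzyl)oxy]methyl}-5-methyloxan-2-yl]acetate, via lithium enolate 6 (not isolated)
Conditions: LiN(iPr)2, THF, −78 °C; then 4; AcOH, −78 °C
Reagents that add atoms: none
Why: Claisen‑type addition of the ester enolate to the lactone carbonyl stops at the tetrahedral stage at −78 °C and gives the hemiketal (major anomer shown; C3 is fixed only in step 4).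

**Step 4**
Reactants: 7 methyl 2-[(2R,5S,6S)-2-hydroxy-6-{[(4-methoxybenzyl)oxy]methyl}-5-methyloxan-2-yl]acetate
Product: 9 methyl 2-[(2R,5S,6S)-6-(hydroxymethyl)-5-methyloxan-2-yl]acetate, via oxane PMB ether 8 (not isolated)
Conditions: Et3SiH, CF3CO2H, CH2Cl2, −40 °C, then rt
Reagents that add atoms: none
Why: Ionic (Kishi‑type) reduction: the silane attacks the oxocarbenium ion axially, giving the 2,6‑cis oxane (C3 R, all substituents equatorial), and on warming the acid cleaves the PMB ether, whose cation the silane reduces.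

**Step 5**
Reactants: 9 methyl 2-[(2R,5S,6S)-6-(hydroxymethyl)-5-methyloxan-2-yl]acetate
Product: 10 methyl 2-[(2R,5S,6S)-6-formyl-5-methyloxan-2-yl]acetate
Conditions: TEMPO (10 mol%), PhI(OAc)2, CH2Cl2, rt
Reagents that add atoms: none
Why: TEMPO‑catalysed oxidation of the primary alcohol stops at the aldehyde under non‑basic conditions, so C7 is not epimerised.

**Step 6**
Reactants: 10 methyl 2-[(2R,5S,6S)-6-formyl-5-methyloxan-2-yl]acetate
Product: 11 methyl 2-[(2R,5S,6S)-6-ethynyl-5-methyloxan-2-yl]acetate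
Conditions: MeC(O)C(N2)P(O)(OMe)2, K2CO3, MeOH, 0 °C to rt
Reagents that add atoms: dimethyl (1-diazo-2-oxopropyl)phosphonate, COP(=O)(OC)C(=[N+]=[N-])C(C)=O
Why: Seyferth–Gilbert homologation with the Ohira–Bestmann reagent turns the aldehyde into the terminal alkyne; C7 stays in its equatorial configuration, which is also the thermodynamically preferred one under the mild base.

**Step 7**
Reactants: 12 (2R)-3-bromo-2-methylpropan-1-ol; 13 lithium acetylide–ethylenediamine complex
Product: 14 (2S)-2-methylpent-4-yn-1-ol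
Conditions: LiC≡CH·H2NCH2CH2NH2 (3 equiv), DMSO, 0 °C to rt
Reagents that add atoms: none
Why: SN2 displacement of the primary bromide by acetylide (excess reagent covers the hydroxyl proton); C12 comes from the chiral pool and is not at the reacting carbon (the descriptor changes only through CIP priorities).

**Step 8**
Reactants: 15 racemic (3E)-pent-3-en-2-ol
Product: 16 (2R,3E)-pent-3-en-2-ol
Conditions: Ti(OiPr)4 (10 mol%), L-(+)-diisopropyl tartrate (15 mol%), t-BuOOH (0.6 equiv), 4 Å sieves, CH2Cl2, −20 °C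
Reagents that add atoms: none
Why: Sharpless kinetic resolution: with L‑(+)‑tartrate the (S)‑alcohol is epoxidised far faster, so the (R)‑alcohol (C18) is recovered in high ee at about 55–60% conversion.

**Step 9**
Reactants: 16 (2R,3E)-pent-3-en-2-ol
Product: 17 tert-butyldimethyl{[(2R,3E)-pent-3-en-2-yl]oxy}silane
Conditions: TBSCl, imidazole, DMF, rt
Reagents that add atoms: tert-butyldimethylsilyl chloride, CC(C)(C)[Si](C)(C)Cl
Why: Standard silylation; the TBS group masks O18 through the C–C coupling and the O17 methylation.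

**Step 10**
Reactants: 17 tert-butyldimethyl{[(2R,3E)-pent-3-en-2-yl]oxy}silane
Product: 18 tert-butyldimethyl{(1R)-1-[(2R,3S)-3-methyloxiran-2-yl]ethoxy}silane
Conditions: L-fructose-derived Shi ketone (30 mol%), KHSO5 (Oxone), K2CO3, Bu4NHSO4, MeCN/CH2(OMe)2/aq. Na2B4O7 buffer, 0 °C
Reagents that add atoms: potassium peroxymonosulfate, [K+].[O-]S(=O)(=O)OO
Why: Shi epoxidation: the chiral dioxirane transfers oxygen to one face of the trans‑alkene under catalyst control, setting C16 and C17 threo to C18 (the L‑fructose‑derived ketone is the enantiomer that gives this face).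

**Step 11**
Reactants: 14 (2S)-2-methylpent-4-yn-1-ol; 18 tert-butyldimethyl{(1R)-1-[(2R,3S)-3-methyloxiran-2-yl]ethoxy}silane
Product: 21 (2S,4E,6S,7R,8R)-8-[(tert-butyldimethylsilyl)oxy]-2,4,6-trimethylnon-4-ene-1,7-diol, via alkenylalane 19 (not isolated), via lithium alkenylalanate 20 (not isolated)
Conditions: Me3Al (3 equiv), Cp2ZrCl2 (25 mol%), CH2Cl2, 0 °C to rt; volatiles removed; n-BuLi (1 equiv per alkenyl–Al), Et2O/hexane, −78 °C; then 18, BF3·OEt2, −78 °C
Reagents that add atoms: trimethylaluminium, C[Al](C)C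
Why: Proposed new method: one‑pot Zr‑catalysed syn‑methylalumination of the unprotected alkynol (Me and Al add cis, so C14=C15 is E), conversion of the alkenylalane into its lithium alanate, and BF3‑assisted opening of 18, in which the sp2 ligand is transferred in preference to methyl or butyl and attacks C16 with inversion because C16 is the less hindered epoxide carbon and C17 is deactivated by the adjacent C–OSi dipole, so the C15–C16 bond and the C16 stereocentre arise in one operation; the closest known reactions are the Negishi carboalumination–alanate opening of oxirane and terminal epoxides and the BF3‑assisted opening of cyclohexene oxide by alanates, which to my knowledge have not been shown for an acyclic trans‑epoxide flanked by a silyloxy stereocentre or with an alanate made from a free alkynol.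

**Step 12**
Reactants: 21 (2S,4E,6S,7R,8R)-8-[(tert-butyldimethylsilyl)oxy]-2,4,6-trimethylnon-4-ene-1,7-diol
Product: 22 (2S,4E,6S,7R,8R)-8-[(tert-butyldimethylsilyl)oxy]-7-hydroxy-2,4,6-trimethylnon-4-enal
Conditions: TEMPO (10 mol%), PhI(OAc)2, CH2Cl2, rt
Reagents that add atoms: none
Why: TEMPO/PhI(OAc)2 oxidises the primary alcohol chemoselectively in the presence of the hindered secondary alcohol and stops at the aldehyde without epimerising C12.

**Step 13**
Reactants: 22 (2S,4E,6S,7R,8R)-8-[(tert-butyldimethylsilyl)oxy]-7-hydroxy-2,4,6-trimethylnon-4-enal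
Product: 23 (2R,3R,4S,5E,8S,9E)-2-[(tert-butyldimethylsilyl)oxy]-10-iodo-4,6,8-trimethyldeca-5,9-dien-3-ol
Conditions: CrCl2 (8 equiv), CHI3 (3 equiv), THF/1,4-dioxane, 0 °C to rt
Reagents that add atoms: iodoform, IC(I)I
Why: Takai olefination: the gem‑dichromium reagent from iodoform converts the aldehyde into the (E)‑vinyl iodide (C10=C11) under non‑basic conditions that leave C12 and the free hydroxyl untouched.

**Step 14**
Reactants: 23 (2R,3R,4S,5E,8S,9E)-2-[(tert-butyldimethylsilyl)oxy]-10-iodo-4,6,8-trimethyldeca-5,9-dien-3-ol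
Product: 24 tert-butyl{[(2R,3R,4S,5E,8S,9E)-10-iodo-3-methoxy-4,6,8-trimethyldeca-5,9-dien-2-yl]oxy}dimethylsilane
Conditions: MeOTf, 2,6-di-tert-butyl-4-methylpyridine, CH2Cl2, rt
Reagents that add atoms: methyl trifluoromethanesulfonate, COS(=O)(=O)C(F)(F)F
Why: O‑Methylation with methyl triflate and a hindered pyridine is non‑basic, so the neighbouring TBS group does not migrate and C17 keeps its configuration.

**Step 15**
Reactants: 11 methyl 2-[(2R,5S,6S)-6-ethynyl-5-methyloxan-2-yl]acetate; 24 tert-butyl{[(2R,3R,4S,5E,8S,9E)-10-iodo-3-methoxy-4,6,8-trimethyldeca-5,9-dien-2-yl]oxy}dimethylsilane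
Product: 26 methyl 2-[(2R,5S,6S)-6-[(2E,4E,6S,8E,10S,11R,12R)-12-[(tert-butyldimethylsilyl)oxy]-11-methoxy-6,8,10-trimethyltrideca-2,4,8-trien-2-yl]-5-methyloxan-2-yl]acetate, via alkenylalane 25 (not isolated)
Conditions: Me3Al (2.6 equiv), Cp2ZrCl2 (25 mol%), H2O (1 equiv), CH2Cl2, −20 °C; then 24, ZnCl2 (0.5 equiv), Pd(PPh3)4 (5 mol%), THF, rt
Reagents that add atoms: trimethylaluminium, C[Al](C)C
Why: Negishi Zr‑catalysed syn‑methylalumination puts methyl on C8 and aluminium on C9 (E), and the alkenylalane is cross‑coupled in the same flask with the vinyl iodide under Pd/Zn catalysis with retention at both alkenes, giving the (8E,10E)‑diene.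

**Step 16**
Reactants: 26 methyl 2-[(2R,5S,6S)-6-[(2E,4E,6S,8E,10S,11R,12R)-12-[(tert-butyldimethylsilyl)oxy]-11-methoxy-6,8,10-trimethyltrideca-2,4,8-trien-2-yl]-5-methyloxan-2-yl]acetate
Product: 28 2-[(2R,5S,6S)-6-[(2E,4E,6S,8E,10S,11R,12R)-12-hydroxy-11-methoxy-6,8,10-trimethyltrideca-2,4,8-trien-2-yl]-5-methyloxan-2-yl]acetic acid, via hydroxy ester 27 (not isolated)
Conditions: Bu4NF, THF, rt; then LiOH, MeOH/H2O, rt; aq. HCl to pH 4
Reagents that add atoms: lithium hydroxide, [Li+].[OH-]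
Why: Fluoride removes the TBS ether and hydroxide then saponifies the methyl ester in the same flask; no stereocentre is touched (the 2,6‑cis oxane is the thermodynamic isomer).

**Step 17**
Reactants: 28 2-[(2R,5S,6S)-6-[(2E,4E,6S,8E,10S,11R,12R)-12-hydroxy-11-methoxy-6,8,10-trimethyltrideca-2,4,8-trien-2-yl]-5-methyloxan-2-yl]acetic acid
Product: 29 herboxidiene
Conditions: VO(acac)2 (10 mol%), t-BuOOH, CH2Cl2, −20 °C
Reagents that add atoms: tert-butyl hydroperoxide, CC(C)(C)OO
Why: Hydroxyl‑directed vanadium‑catalysed epoxidation: the C18 hydroxyl binds the vanadium peroxide and delivers oxygen to one face of the bishomoallylic C14=C15 alkene only, setting C14 and C15 (both R) and leaving the diene untouched.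

**Compound list**
1 | 3-methylcyclopent-2-en-1-one | CC1=CC(=O)CC1 | starting material
2 | diphenylbis{[(3S)-3-methylcyclopent-1-en-1-yl]oxy}silane | C[C@H]1CCC(O[Si](c2ccccc2)(c2ccccc2)OC2=C[C@@H](C)CC2)=C1 | intermediate
3 | (2S,3S)-2-{[(4-methoxybenzyl)oxy]methyl}-3-methylcyclopentan-1-one | COc1ccc(COC[C@H]2C(=O)CC[C@@H]2C)cc1 | intermediate
4 | (5S,6S)-6-{[(4-methoxybenzyl)oxy]methyl}-5-methyloxan-2-one | COc1ccc(COC[C@H]2OC(=O)CC[C@@H]2C)cc1 | intermediate
5 | methyl acetate | COC(C)=O | starting material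
6 | lithium 1-methoxyethen-1-olate (lithium enolate of methyl acetate) | [Li]OC(=C)OC | intermediate
7 | methyl 2-[(2R,5S,6S)-2-hydroxy-6-{[(4-methoxybenzyl)oxy]methyl}-5-methyloxan-2-yl]acetate | COc1ccc(COC[C@H]2O[C@@](O)(CC(=O)OC)CC[C@@H]2C)cc1 | intermediate
8 | methyl 2-[(2R,5S,6S)-6-{[(4-methoxybenzyl)oxy]methyl}-5-methyloxan-2-yl]acetate | COc1ccc(COC[C@H]2O[C@@H](CC(=O)OC)CC[C@@H]2C)cc1 | intermediate
9 | methyl 2-[(2R,5S,6S)-6-(hydroxymethyl)-5-methyloxan-2-yl]acetate | OC[C@H]1O[C@@H](CC(=O)OC)CC[C@@H]1C | intermediate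
10 | methyl 2-[(2R,5S,6S)-6-formyl-5-methyloxan-2-yl]acetate | O=C[C@H]1O[C@@H](CC(=O)OC)CC[C@@H]1C | intermediate
11 | methyl 2-[(2R,5S,6S)-6-ethynyl-5-methyloxan-2-yl]acetate | C#C[C@H]1O[C@@H](CC(=O)OC)CC[C@@H]1C | intermediate
12 | (2R)-3-bromo-2-methylpropan-1-ol | BrC[C@H](C)CO | starting material
13 | lithium acetylide–ethylenediamine complex (LiC≡CH·H2NCH2CH2NH2) | [Li]C#C.NCCN | starting material
14 | (2S)-2-methylpent-4-yn-1-ol | C#CC[C@H](C)CO | intermediate
15 | racemic (3E)-pent-3-en-2-ol | C/C=C/C(C)O | starting material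
16 | (2R,3E)-pent-3-en-2-ol | C/C=C/[C@@H](C)O | intermediate
17 | tert-butyldimethyl{[(2R,3E)-pent-3-en-2-yl]oxy}silane | C/C=C/[C@@H](C)O[Si](C)(C)C(C)(C)C | intermediate
18 | tert-butyldimethyl{(1R)-1-[(2R,3S)-3-methyloxiran-2-yl]ethoxy}silane | C[C@@H](O[Si](C)(C)C(C)(C)C)[C@@H]1O[C@H]1C | intermediate
19 | {(1E,4S)-5-[(dimethylalumanyl)oxy]-2,4-dimethylpent-1-en-1-yl}dimethylalumane | C[Al](C)/C=C(\C)C[C@H](C)CO[Al](C)C | intermediate
20 | lithium butyl{(1E,4S)-5-[(dimethylalumanyl)oxy]-2,4-dimethylpent-1-en-1-yl}dimethylaluminate | [Li+].CCCC[Al-](C)(C)/C=C(\C)C[C@H](C)CO[Al](C)C | intermediate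
21 | (2S,4E,6S,7R,8R)-8-[(tert-butyldimethylsilyl)oxy]-2,4,6-trimethylnon-4-ene-1,7-diol | OC[C@@H](C)C/C(C)=C/[C@H](C)[C@@H](O)[C@@H](C)O[Si](C)(C)C(C)(C)C | intermediate
22 | (2S,4E,6S,7R,8R)-8-[(tert-butyldimethylsilyl)oxy]-7-hydroxy-2,4,6-trimethylnon-4-enal | O=C[C@@H](C)C/C(C)=C/[C@H](C)[C@@H](O)[C@@H](C)O[Si](C)(C)C(C)(C)C | intermediate
23 | (2R,3R,4S,5E,8S,9E)-2-[(tert-butyldimethylsilyl)oxy]-10-iodo-4,6,8-trimethyldeca-5,9-dien-3-ol | I/C=C/[C@@H](C)C/C(C)=C/[C@H](C)[C@@H](O)[C@@H](C)O[Si](C)(C)C(C)(C)C | intermediate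
24 | tert-butyl{[(2R,3R,4S,5E,8S,9E)-10-iodo-3-methoxy-4,6,8-trimethyldeca-5,9-dien-2-yl]oxy}dimethylsilane | I/C=C/[C@@H](C)C/C(C)=C/[C@H](C)[C@@H](OC)[C@@H](C)O[Si](C)(C)C(C)(C)C | intermediate
25 | methyl 2-[(2R,5S,6S)-6-[(1E)-1-(dimethylalumanyl)prop-1-en-2-yl]-5-methyloxan-2-yl]acetate | C[Al](C)/C=C(\C)[C@H]1O[C@@H](CC(=O)OC)CC[C@@H]1C | intermediate
26 | methyl 2-[(2R,5S,6S)-6-[(2E,4E,6S,8E,10S,11R,12R)-12-[(tert-butyldimethylsilyl)oxy]-11-methoxy-6,8,10-trimethyltrideca-2,4,8-trien-2-yl]-5-methyloxan-2-yl]acetate | CO[C@H]([C@@H](C)/C=C(\C)C[C@H](C)/C=C/C=C(\C)[C@H]1O[C@@H](CC(=O)OC)CC[C@@H]1C)[C@@H](C)O[Si](C)(C)C(C)(C)C | intermediate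
27 | methyl 2-[(2R,5S,6S)-6-[(2E,4E,6S,8E,10S,11R,12R)-12-hydroxy-11-methoxy-6,8,10-trimethyltrideca-2,4,8-trien-2-yl]-5-methyloxan-2-yl]acetate | CO[C@H]([C@@H](C)/C=C(\C)C[C@H](C)/C=C/C=C(\C)[C@H]1O[C@@H](CC(=O)OC)CC[C@@H]1C)[C@@H](C)O | intermediate
28 | 2-[(2R,5S,6S)-6-[(2E,4E,6S,8E,10S,11R,12R)-12-hydroxy-11-methoxy-6,8,10-trimethyltrideca-2,4,8-trien-2-yl]-5-methyloxan-2-yl]acetic acid | CO[C@H]([C@@H](C)/C=C(\C)C[C@H](C)/C=C/C=C(\C)[C@H]1O[C@@H](CC(=O)O)CC[C@@H]1C)[C@@H](C)O | intermediate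
29 | herboxidiene: 2-[(2R,5S,6S)-6-[(2E,4E,6S)-7-[(2R,3R)-3-[(2R,3R,4R)-4-hydroxy-3-methoxypentan-2-yl]-2-methyloxiran-2-yl]-6-methylhepta-2,4-dien-2-yl]-5-methyloxan-2-yl]acetic acid | CO[C@H]([C@@H](C)[C@H]1O[C@]1(C)C[C@H](C)/C=C/C=C(\C)[C@H]1O[C@@H](CC(=O)O)CC[C@@H]1C)[C@@H](C)O | target

**Step count and risks**
Total step count: 17 (oxane half 6, side chain 8, end game 3).
Longest linear sequence: 10 steps (15 → 16 → 17 → 18 → 21 → 22 → 23 → 24 → 26 → 28 → 29, steps 8–17).

The three steps most likely to fail: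

Step 10 (catalyst‑controlled epoxidation). The alkene is small and carries a bulky allylic silyl ether, so face selectivity may be modest, and the less common L‑fructose‑derived ketone is required. The fallback sets out from 15 and comes back at 18. The kinetic resolution of step 8 is stopped near 45% conversion and its epoxide is kept: the erythro epoxy alcohol (1S)-1-[(2S,3S)-3-methyloxiran-2-yl]ethan-1-ol F1 already has the oxirane configuration of 18. Mitsunobu inversion of the carbinol (4‑nitrobenzoic acid, PPh3, DIAD) gives (1R)-1-[(2R,3S)-3-methyloxiran-2-yl]ethyl 4-nitrobenzoate F2. Brief methanolysis (K2CO3, MeOH, 0 °C) gives the threo epoxy alcohol (1R)-1-[(2S,3S)-3-methyloxiran-2-yl]ethan-1-ol F3, and silylation as in step 9 gives 18.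

Step 11 (the proposed new step). The risks are methyl or butyl transfer instead of alkenyl transfer, attack at C17, and Lewis‑acid rearrangement of 18 (hydride shift from C18). The fallback uses known chemistry, sets out from 14 and comes back at 21. Zr‑catalysed methylalumination of 14 (through 19) is quenched with I2 to give the isolated vinyl iodide (2S,4E)-5-iodo-2,4-dimethylpent-4-en-1-ol F4. MeLi (1 equiv) and then t‑BuLi (2 equiv) at −78 °C give lithium (2S,4E)-5-lithio-2,4-dimethylpent-4-en-1-olate F5, which opens 18 at C16 with inversion in the presence of BF3·OEt2 (the established organolithium/BF3 epoxide opening) to give 21.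

Step 15 (one‑pot methylalumination and cross‑coupling). The risks are attack of Me3Al on the methyl ester during a slow carbometalation, and protodemetalation or homocoupling that wastes the advanced iodide 24. The fallback sets out from 11 and 24 and comes back at 26. The methylalumination of 11 (through 25) is quenched with I2 to give the isolated methyl 2-[(2R,5S,6S)-6-[(1E)-1-iodoprop-1-en-2-yl]-5-methyloxan-2-yl]acetate F6. Compound 24 is converted by Miyaura borylation (B2pin2, PdCl2(PPh3)2, PPh3, KOPh, toluene, 50 °C) into tert-butyl{[(2R,3R,4S,5E,8S,9E)-3-methoxy-4,6,8-trimethyl-10-(4,4,5,5-tetramethyl-1,3,2-dioxaborolan-2-yl)deca-5,9-dien-2-yl]oxy}dimethylsilane F7. Suzuki coupling of F6 with F7 (PdCl2(dppf), K3PO4, DMF/H2O, rt) gives 26.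

**Further compounds**
F1 | step 10 | (1S)-1-[(2S,3S)-3-methyloxiran-2-yl]ethan-1-ol | C[C@H](O)[C@@H]1O[C@H]1C
F2 | step 10 | (1R)-1-[(2R,3S)-3-methyloxiran-2-yl]ethyl 4-nitrobenzoate | C[C@@H](OC(=O)c1ccc(cc1)[N+](=O)[O-])[C@@H]1O[C@H]1C
F3 | step 10 | (1R)-1-[(2S,3S)-3-methyloxiran-2-yl]ethan-1-ol | C[C@@H](O)[C@@H]1O[C@H]1C
F4 | step 11 | (2S,4E)-5-iodo-2,4-dimethylpent-4-en-1-ol | I/C=C(\C)C[C@H](C)CO
F5 | step 11 | lithium (2S,4E)-5-lithio-2,4-dimethylpent-4-en-1-olate | [Li]/C=C(\C)C[C@H](C)CO[Li]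
F6 | step 15 | methyl 2-[(2R,5S,6S)-6-[(1E)-1-iodoprop-1-en-2-yl]-5-methyloxan-2-yl]acetate | I/C=C(\C)[C@H]1O[C@@H](CC(=O)OC)CC[C@@H]1C
F7 | step 15 | tert-butyl{[(2R,3R,4S,5E,8S,9E)-3-methoxy-4,6,8-trimethyl-10-(4,4,5,5-tetramethyl-1,3,2-dioxaborolan-2-yl)deca-5,9-dien-2-yl]oxy}dimethylsilane | CC1(C)OB(/C=C/[C@@H](C)C/C(C)=C/[C@H](C)[C@@H](OC)[C@@H](C)O[Si](C)(C)C(C)(C)C)OC1(C)C
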